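**Plan**

1. Retrosynthesis: the phenol O–Si bond and the C5–propenyl bond (Suzuki–Miyaura) are cut first, and the C3 methyl is traced back to a C3 ethyl ester. Then the C2–C3 bond is cut (carbene C–H insertion), followed by the C3–C3a bond (aryl iodide plus ethyl diazoacetate) and the O1–C2 bond (phenol benzylation).
2. Forward: a ring B benzyl bromide (from syringaldehyde) and a ring A iodophenol (from 4-bromo-2-methoxyphenol) are joined as an aryl benzyl ether, and the diazoacetate is attached to ring A. The dihydrofuran ring is the only ring formed, and it closes in the carbene step.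
3. Enabling feature: C2 is a benzylic ether carbon lying between O1 and the electron-rich ring B, and it is the fifth atom from C3 along C3–C3a–C7a–O1–C2. A carbene at C3 can therefore reach the C2–H bond and close the five-membered ring.
4. Stereochemistry: C2 (S) is set by the chiral dirhodium carboxylate in the insertion. C3 (S) is set afterwards by base epimerisation of the kinetic cis ester to the trans ester, relative to the fixed C2. The E alkene arrives intact with the boronic acid.
5. End game: ester to methyl (reduction, tosylation, hydride displacement), propenyl coupling at the C5 bromide, and fluoride removal of the silyl group so that no acid meets the styrene or the benzylic ether.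

Key step: step 7

Remark on the chemistry: the sense of induction is assumed by analogy with simpler 2-(benzyloxy)aryl diazoacetates, for which the (S)-phthaloyl-tert-leucinate catalyst is expected to give the 2R series; the R catalyst is therefore specified for the 2S target, and its mirror image (or, in the fallback, the mirror-image auxiliary) would be used if the sense proved opposite.

**Route**

Step 1
Reactants: 1 syringaldehyde (4-hydroxy-3,5-dimethoxybenzaldehyde)
Product: 2 3,5-dimethoxy-4-[(triisopropylsilyl)oxy]benzaldehyde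
Conditions: TIPSCl, imidazole, DMF, rt
Reagents that add atoms: chlorotri(propan-2-yl)silane (TIPSCl), CC(C)[Si](Cl)(C(C)C)C(C)C
Why: Silylation of an acidic phenol with a trialkylsilyl chloride and imidazole is standard protection, and the bulky silyl ether, shielded by two flanking methoxy groups, should resist the later basic and hydridic steps yet fall to fluoride without acid.

Step 2
Reactants: 2 3,5-dimethoxy-4-[(triisopropylsilyl)oxy]benzaldehyde
Product: 3 {3,5-dimethoxy-4-[(triisopropylsilyl)oxy]phenyl}methanol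
Conditions: NaBH4, MeOH/THF, 0 °C
Reagents that add atoms: none
Why: Borohydride reduction of an aromatic aldehyde to the benzylic alcohol is chemoselective and should leave the aryl silyl ether untouched at 0 °C.

Step 3
Reactants: 3 {3,5-dimethoxy-4-[(triisopropylsilyl)oxy]phenyl}methanol
Product: 4 5-(bromomethyl)-1,3-dimethoxy-2-[(triisopropylsilyl)oxy]benzene
Conditions: CBr4, PPh3, CH2Cl2, 0 °C
Reagents that add atoms: tetrabromomethane, BrC(Br)(Br)Br
Why: The Appel reaction converts the primary benzylic alcohol into the bromide under neutral conditions, so no hydrogen bromide threatens the silyl ether, and the electron-rich bromide is used without storage.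

Step 4
Reactants: 5 4-bromo-2-methoxyphenol
Product: 6 4-bromo-2-iodo-6-methoxyphenol
Conditions: NIS, TsOH·H2O (cat.), MeCN, 0 °C to rt
Reagents that add atoms: N-iodosuccinimide, O=C1CCC(=O)N1I
Why: Electrophilic aromatic iodination is directed by the free hydroxyl, the strongest donor, to its only open ortho position because the para position carries bromine.

Step 5
Reactants: 6 4-bromo-2-iodo-6-methoxyphenol; 4 5-(bromomethyl)-1,3-dimethoxy-2-[(triisopropylsilyl)oxy]benzene
Product: 7 5-bromo-2-({3,5-dimethoxy-4-[(triisopropylsilyl)oxy]benzyl}oxy)-1-iodo-3-methoxybenzene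
Conditions: K2CO3, DMF, rt
Reagents that add atoms: none
Why: Williamson ether synthesis, in which the 2,6-disubstituted phenoxide is alkylated on oxygen by the reactive benzylic bromide under conditions that leave the aryl silyl ether and both aryl halides alone.

Step 6
Reactants: 7 5-bromo-2-({3,5-dimethoxy-4-[(triisopropylsilyl)oxy]benzyl}oxy)-1-iodo-3-methoxybenzene; 8 ethyl diazoacetate
Product: 9 ethyl 2-[5-bromo-2-({3,5-dimethoxy-4-[(triisopropylsilyl)oxy]benzyl}oxy)-3-methoxyphenyl]-2-diazoacetate
Conditions: Pd(PPh3)4 (cat.), Et3N, Bu4NBr, MeCN, rt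
Reagents that add atoms: none
Why: Palladium-catalysed C–H arylation of ethyl diazoacetate with an aryl iodide, in which zerovalent palladium inserts into the C–I bond in preference to C–Br at room temperature, the amine-deprotonated diazoacetate is transferred to palladium and reductive elimination forms the C3–C3a bond with the diazo group intact.

Step 7
Reactants: 9 ethyl 2-[5-bromo-2-({3,5-dimethoxy-4-[(triisopropylsilyl)oxy]benzyl}oxy)-3-methoxyphenyl]-2-diazoacetate
Product: 10 ethyl (2S,3R)-5-bromo-2-{3,5-dimethoxy-4-[(triisopropylsilyl)oxy]phenyl}-7-methoxy-2,3-dihydro-1-benzofuran-3-carboxylate (cis)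
Conditions: Rh2(R-PTTL)4 [dirhodium tetrakis(N-phthaloyl-(R)-tert-leucinate)] (2 mol %), toluene, −78 to −60 °C
Reagents that add atoms: none
Why: Rh2(R-PTTL)4, a divalent rhodium dimer, expels N2 from the donor/acceptor diazo ester, and the electrophilic rhodium carbene at C3 takes the C2 hydrogen with hydride character while the C2–C3 bond forms in one concerted, asynchronous three-centre event. The closest known reaction type is the enantioselective intramolecular C–H insertion of 2-(benzyloxy)aryl diazoacetates under dirhodium N-phthaloyl amino acid carboxylate catalysis, which delivers cis-2-aryl-2,3-dihydrobenzofuran-3-carboxylates. The dihydrofuran ring closes in the 1,5-insertion mode, with C3 bonding to C2 as the fifth atom of the chain C3–C3a–C7a–O1–C2. C2 is controlled by the chiral carboxylate ligands, which select one of the two enantiotopic benzylic hydrogens, and C3 by the compact insertion transition state that places the ester and the aryl group cis (this centre is corrected in step 8). The step needs chemoselectivity for the C2–H bond over the methoxy C–H bonds and the arene π systems, and this should be secured by the activation of C2–H by O1 and ring B and by the intramolecular five-membered geometry at low temperature.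

Step 8
Reactants: 10 ethyl (2S,3R)-5-bromo-2-{3,5-dimethoxy-4-[(triisopropylsilyl)oxy]phenyl}-7-methoxy-2,3-dihydro-1-benzofuran-3-carboxylate (cis)
Product: 11 ethyl (2S,3S)-5-bromo-2-{3,5-dimethoxy-4-[(triisopropylsilyl)oxy]phenyl}-7-methoxy-2,3-dihydro-1-benzofuran-3-carboxylate (trans)
Conditions: NaOEt (cat.), EtOH/THF, 0 °C to rt
Reagents that add atoms: none
Why: Base-mediated epimerisation, in which catalytic ethoxide reversibly enolises the α-aryl ester at C3 and reprotonation should give the more stable trans isomer, while C2 is not acidic and ring opening by β-elimination would be the reverse of a disfavoured 5-endo-trig closure, so C2 keeps its configuration.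

Step 9
Reactants: 11 ethyl (2S,3S)-5-bromo-2-{3,5-dimethoxy-4-[(triisopropylsilyl)oxy]phenyl}-7-methoxy-2,3-dihydro-1-benzofuran-3-carboxylate (trans)
Product: 12 [(2S,3R)-5-bromo-2-{3,5-dimethoxy-4-[(triisopropylsilyl)oxy]phenyl}-7-methoxy-2,3-dihydro-1-benzofuran-3-yl]methanol (trans; the C3 descriptor changes only through priority)
Conditions: LiAlH4, THF, 0 °C
Reagents that add atoms: none
Why: Hydride reduction of the ester to the primary alcohol at 0 °C should not touch the aryl bromide, the hindered aryl silyl ether or either stereocentre.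

Step 10
Reactants: 12 [(2S,3R)-5-bromo-2-{3,5-dimethoxy-4-[(triisopropylsilyl)oxy]phenyl}-7-methoxy-2,3-dihydro-1-benzofuran-3-yl]methanol
Product: 13 [(2S,3R)-5-bromo-2-{3,5-dimethoxy-4-[(triisopropylsilyl)oxy]phenyl}-7-methoxy-2,3-dihydro-1-benzofuran-3-yl]methyl 4-methylbenzenesulfonate
Conditions: TsCl, Et3N, DMAP (cat.), CH2Cl2, 0 °C to rt
Reagents that add atoms: 4-methylbenzenesulfonyl chloride, Cc1ccc(cc1)S(Cl)(=O)=O
Why: Sulfonylation of the only hydroxyl group, a primary alcohol, under amine base with nucleophilic catalysis gives the tosylate without change at C2 or C3.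

Step 11
Reactants: 13 [(2S,3R)-5-bromo-2-{3,5-dimethoxy-4-[(triisopropylsilyl)oxy]phenyl}-7-methoxy-2,3-dihydro-1-benzofuran-3-yl]methyl 4-methylbenzenesulfonate
Product: 14 (2S,3S)-5-bromo-2-{3,5-dimethoxy-4-[(triisopropylsilyl)oxy]phenyl}-7-methoxy-3-methyl-2,3-dihydro-1-benzofuran
Conditions: LiEt3BH, THF, 0 °C to rt
Reagents that add atoms: none
Why: SN2 hydride displacement of a β-branched primary tosylate by LiEt3BH is the standard deoxygenation and should turn CH2OTs into the C3 methyl group while the aryl bromide, the ethers and the silyl ether stay inert at this temperature.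

Step 12
Reactants: 14 (2S,3S)-5-bromo-2-{3,5-dimethoxy-4-[(triisopropylsilyl)oxy]phenyl}-7-methoxy-3-methyl-2,3-dihydro-1-benzofuran; 15 (E)-prop-1-enylboronic acid
Product: 16 (2S,3S)-2-{3,5-dimethoxy-4-[(triisopropylsilyl)oxy]phenyl}-7-methoxy-3-methyl-5-[(E)-prop-1-enyl]-2,3-dihydro-1-benzofuran
Conditions: Pd(PPh3)4 (cat.), K2CO3, 1,4-dioxane/H2O, 85 °C
Reagents that add atoms: none
Why: Suzuki–Miyaura coupling at the only C–Br bond proceeds with retention of the E geometry of the alkenylboronic acid, and any premature loss of the silyl group to the aqueous base would simply give the target early.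

Step 13
Reactants: 16 (2S,3S)-2-{3,5-dimethoxy-4-[(triisopropylsilyl)oxy]phenyl}-7-methoxy-3-methyl-5-[(E)-prop-1-enyl]-2,3-dihydro-1-benzofuran
Product: 17 odoratisol A, 4-[(2S,3S)-7-methoxy-3-methyl-5-[(E)-prop-1-enyl]-2,3-dihydro-1-benzofuran-2-yl]-2,6-dimethoxyphenol
Conditions: Bu4NF, AcOH, THF, 0 °C
Reagents that add atoms: none
Why: Fluoride-mediated desilylation cleaves the aryl Si–O bond, and acetic acid buffering keeps the liberated phenol protonated so that neither the benzylic C2–O1 bond nor the propenyl group should be disturbed.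

**Compound list**

1 | syringaldehyde (4-hydroxy-3,5-dimethoxybenzaldehyde) | COc1cc(C=O)cc(OC)c1O | starting material
2 | 3,5-dimethoxy-4-[(triisopropylsilyl)oxy]benzaldehyde | COc1cc(C=O)cc(OC)c1O[Si](C(C)C)(C(C)C)C(C)C | intermediate
3 | {3,5-dimethoxy-4-[(triisopropylsilyl)oxy]phenyl}methanol | COc1cc(CO)cc(OC)c1O[Si](C(C)C)(C(C)C)C(C)C | intermediate
4 | 5-(bromomethyl)-1,3-dimethoxy-2-[(triisopropylsilyl)oxy]benzene | COc1cc(CBr)cc(OC)c1O[Si](C(C)C)(C(C)C)C(C)C | intermediate
5 | 4-bromo-2-methoxyphenol | COc1cc(Br)ccc1O | starting material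
6 | 4-bromo-2-iodo-6-methoxyphenol | COc1cc(Br)cc(I)c1O | intermediate
7 | 5-bromo-2-({3,5-dimethoxy-4-[(triisopropylsilyl)oxy]benzyl}oxy)-1-iodo-3-methoxybenzene | COc1cc(Br)cc(I)c1OCc1cc(OC)c(O[Si](C(C)C)(C(C)C)C(C)C)c(OC)c1 | intermediate
8 | ethyl diazoacetate | CCOC(=O)C=[N+]=[N-] | starting material
9 | ethyl 2-[5-bromo-2-({3,5-dimethoxy-4-[(triisopropylsilyl)oxy]benzyl}oxy)-3-methoxyphenyl]-2-diazoacetate | CCOC(=O)C(=[N+]=[N-])c1cc(Br)cc(OC)c1OCc1cc(OC)c(O[Si](C(C)C)(C(C)C)C(C)C)c(OC)c1 | intermediate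
10 | ethyl (2S,3R)-5-bromo-2-{3,5-dimethoxy-4-[(triisopropylsilyl)oxy]phenyl}-7-methoxy-2,3-dihydro-1-benzofuran-3-carboxylate (cis) | Brc1cc(OC)c2c(c1)[C@@H](C(=O)OCC)[C@@H](c1cc(OC)c(O[Si](C(C)C)(C(C)C)C(C)C)c(OC)c1)O2 | intermediate
11 | ethyl (2S,3S)-5-bromo-2-{3,5-dimethoxy-4-[(triisopropylsilyl)oxy]phenyl}-7-methoxy-2,3-dihydro-1-benzofuran-3-carboxylate (trans) | Brc1cc(OC)c2c(c1)[C@H](C(=O)OCC)[C@@H](c1cc(OC)c(O[Si](C(C)C)(C(C)C)C(C)C)c(OC)c1)O2 | intermediate
12 | [(2S,3R)-5-bromo-2-{3,5-dimethoxy-4-[(triisopropylsilyl)oxy]phenyl}-7-methoxy-2,3-dihydro-1-benzofuran-3-yl]methanol (trans) | Brc1cc(OC)c2c(c1)[C@H](CO)[C@@H](c1cc(OC)c(O[Si](C(C)C)(C(C)C)C(C)C)c(OC)c1)O2 | intermediate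
13 | [(2S,3R)-5-bromo-2-{3,5-dimethoxy-4-[(triisopropylsilyl)oxy]phenyl}-7-methoxy-2,3-dihydro-1-benzofuran-3-yl]methyl 4-methylbenzenesulfonate (trans) | Brc1cc(OC)c2c(c1)[C@H](COS(=O)(=O)c1ccc(C)cc1)[C@@H](c1cc(OC)c(O[Si](C(C)C)(C(C)C)C(C)C)c(OC)c1)O2 | intermediate
14 | (2S,3S)-5-bromo-2-{3,5-dimethoxy-4-[(triisopropylsilyl)oxy]phenyl}-7-methoxy-3-methyl-2,3-dihydro-1-benzofuran (trans) | Brc1cc(OC)c2c(c1)[C@H](C)[C@@H](c1cc(OC)c(O[Si](C(C)C)(C(C)C)C(C)C)c(OC)c1)O2 | intermediate
15 | (E)-prop-1-enylboronic acid | C/C=C/B(O)O | starting material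
16 | (2S,3S)-2-{3,5-dimethoxy-4-[(triisopropylsilyl)oxy]phenyl}-7-methoxy-3-methyl-5-[(E)-prop-1-enyl]-2,3-dihydro-1-benzofuran | C/C=C/c1cc(OC)c2c(c1)[C@H](C)[C@@H](c1cc(OC)c(O[Si](C(C)C)(C(C)C)C(C)C)c(OC)c1)O2 | intermediate
17 | odoratisol A, 4-[(2S,3S)-7-methoxy-3-methyl-5-[(E)-prop-1-enyl]-2,3-dihydro-1-benzofuran-2-yl]-2,6-dimethoxyphenol | C/C=C/c1cc(OC)c2c(c1)[C@H](C)[C@@H](c1cc(OC)c(O)c(OC)c1)O2 | target

**Totals**

Total step count: 13. Longest linear sequence: 12 steps (steps 1–3 and 5–13, from syringaldehyde).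

**Steps most likely to fail, with fallbacks**

Step 7. What may go wrong: the chiral carboxylate ligands may discriminate poorly between the two enantiotopic C2 hydrogens of this trioxygenated benzyl ether, or the carbene may be diverted to ring B, so that enantiomeric purity or conversion suffers. The fallback moves stereocontrol from the catalyst alone to a lactamide auxiliary bound covalently to the ester. It sets out from iodide 7. Ethyl (S)-lactate is heated with pyrrolidine to give (2S)-2-hydroxy-1-(pyrrolidin-1-yl)propan-1-one F1. Acylation with bromoacetyl bromide and pyridine in CH2Cl2 gives (2S)-1-oxo-1-(pyrrolidin-1-yl)propan-2-yl bromoacetate F2. Treatment with N,N'-ditosylhydrazine and DBU in THF at 0 °C gives (2S)-1-oxo-1-(pyrrolidin-1-yl)propan-2-yl diazoacetate F3. F3 is coupled with 7 under the conditions of step 6 to give (2S)-1-oxo-1-(pyrrolidin-1-yl)propan-2-yl 2-[5-bromo-2-({3,5-dimethoxy-4-[(triisopropylsilyl)oxy]benzyl}oxy)-3-methoxyphenyl]-2-diazoacetate F4. Insertion with the matched enantiomer of Rh2(DOSP)4, dirhodium tetrakis[N-(4-dodecylbenzenesulfonyl)prolinate], in CH2Cl2 (catalyst and auxiliary paired so that both favour the 2S series) should give (2S)-1-oxo-1-(pyrrolidin-1-yl)propan-2-yl (2S,3S)-5-bromo-2-{3,5-dimethoxy-4-[(triisopropylsilyl)oxy]phenyl}-7-methoxy-2,3-dihydro-1-benzofuran-3-carboxylate F5. NaOEt in EtOH then exchanges the auxiliary for ethoxide and equilibrates C3, and the route is rejoined at trans ester 11.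

Step 6. What may go wrong: transfer of the diazoacetate to the ortho-alkoxy-hindered arylpalladium iodide may be slow, so that palladium decomposes the diazo ester or the C–Br bond begins to react. The fallback introduces the two-carbon unit as an acetate first and the diazo group afterwards. It sets out from iodide 7. Ethyl bromoacetate and Zn in THF give the Reformatsky reagent bromo(2-ethoxy-2-oxoethyl)zinc F6. Negishi-type cross-coupling of F6 with 7 (Pd(PPh3)4, THF, 45 °C, selective for the C–I bond) gives ethyl 2-[5-bromo-2-({3,5-dimethoxy-4-[(triisopropylsilyl)oxy]benzyl}oxy)-3-methoxyphenyl]acetate F7. Diazo transfer with 4-acetamidobenzenesulfonyl azide and DBU in MeCN at 0 °C to rt rejoins the route at diazo ester 9.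

Step 8. What may go wrong: ethoxide may attack the silicon of the aryl silyl ether, or the equilibration may stall, before C3 is fully inverted. The fallback epimerises at the aldehyde oxidation level, where a weak amine base suffices. It sets out from cis ester 10. LiAlH4 in THF at 0 °C gives [(2S,3S)-5-bromo-2-{3,5-dimethoxy-4-[(triisopropylsilyl)oxy]phenyl}-7-methoxy-2,3-dihydro-1-benzofuran-3-yl]methanol F8 (cis). Dess–Martin periodinane in CH2Cl2 gives (2S,3R)-5-bromo-2-{3,5-dimethoxy-4-[(triisopropylsilyl)oxy]phenyl}-7-methoxy-2,3-dihydro-1-benzofuran-3-carbaldehyde F9 (cis). Et3N in CH2Cl2 at rt equilibrates it to (2S,3S)-5-bromo-2-{3,5-dimethoxy-4-[(triisopropylsilyl)oxy]phenyl}-7-methoxy-2,3-dihydro-1-benzofuran-3-carbaldehyde F10 (trans). NaBH4 in MeOH at 0 °C rejoins the route at trans alcohol 12.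

**Further compounds**

F1 | step 7 | (2S)-2-hydroxy-1-(pyrrolidin-1-yl)propan-1-one | C[C@H](O)C(=O)N1CCCC1
F2 | step 7 | (2S)-1-oxo-1-(pyrrolidin-1-yl)propan-2-yl bromoacetate | C[C@H](OC(=O)CBr)C(=O)N1CCCC1
F3 | step 7 | (2S)-1-oxo-1-(pyrrolidin-1-yl)propan-2-yl diazoacetate | C[C@H](OC(=O)C=[N+]=[N-])C(=O)N1CCCC1
F4 | step 7 | (2S)-1-oxo-1-(pyrrolidin-1-yl)propan-2-yl 2-[5-bromo-2-({3,5-dimethoxy-4-[(triisopropylsilyl)oxy]benzyl}oxy)-3-methoxyphenyl]-2-diazoacetate | C[C@H](OC(=O)C(=[N+]=[N-])c1cc(Br)cc(OC)c1OCc1cc(OC)c(O[Si](C(C)C)(C(C)C)C(C)C)c(OC)c1)C(=O)N1CCCC1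
F5 | step 7 | (2S)-1-oxo-1-(pyrrolidin-1-yl)propan-2-yl (2S,3S)-5-bromo-2-{3,5-dimethoxy-4-[(triisopropylsilyl)oxy]phenyl}-7-methoxy-2,3-dihydro-1-benzofuran-3-carboxylate | Brc1cc(OC)c2c(c1)[C@H](C(=O)O[C@@H](C)C(=O)N1CCCC1)[C@@H](c1cc(OC)c(O[Si](C(C)C)(C(C)C)C(C)C)c(OC)c1)O2
F6 | step 6 | bromo(2-ethoxy-2-oxoethyl)zinc | CCOC(=O)C[Zn]Br
F7 | step 6 | ethyl 2-[5-bromo-2-({3,5-dimethoxy-4-[(triisopropylsilyl)oxy]benzyl}oxy)-3-methoxyphenyl]acetate | CCOC(=O)Cc1cc(Br)cc(OC)c1OCc1cc(OC)c(O[Si](C(C)C)(C(C)C)C(C)C)c(OC)c1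
F8 | step 8 | [(2S,3S)-5-bromo-2-{3,5-dimethoxy-4-[(triisopropylsilyl)oxy]phenyl}-7-methoxy-2,3-dihydro-1-benzofuran-3-yl]methanol (cis) | Brc1cc(OC)c2c(c1)[C@@H](CO)[C@@H](c1cc(OC)c(O[Si](C(C)C)(C(C)C)C(C)C)c(OC)c1)O2
F9 | step 8 | (2S,3R)-5-bromo-2-{3,5-dimethoxy-4-[(triisopropylsilyl)oxy]phenyl}-7-methoxy-2,3-dihydro-1-benzofuran-3-carbaldehyde (cis) | Brc1cc(OC)c2c(c1)[C@@H](C=O)[C@@H](c1cc(OC)c(O[Si](C(C)C)(C(C)C)C(C)C)c(OC)c1)O2
F10 | step 8 | (2S,3S)-5-bromo-2-{3,5-dimethoxy-4-[(triisopropylsilyl)oxy]phenyl}-7-methoxy-2,3-dihydro-1-benzofuran-3-carbaldehyde (trans) | Brc1cc(OC)c2c(c1)[C@H](C=O)[C@@H](c1cc(OC)c(O[Si](C(C)C)(C(C)C)C(C)C)c(OC)c1)O2
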